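**Retrosynthetic overview**

1. Target 11 ⇐ hydroxy lactone 10 by forming the C8–O bond: an aerobic palladium-catalysed dehydrogenative cycloetherification closes the oxolane last and sets C8 and the E C9=C10 alkene.
2. 10 ⇐ epoxy acid 9 by forming the C4–O bond: 5-exo epoxide-opening lactonisation with inversion at C4 (lactone ring formed second).
3. 9 ⇐ epoxy alcohol 6 plus an acetate enolate (C2–C3 bond); 6 ⇐ allylic alcohol 5 by Sharpless epoxidation (oxirane formed first, sets C4 and C5).
4. 5 ⇐ ambliofuran 4 by allylic oxidation; 4 ⇐ farnesyl chloride 1 + 3-(chloromethyl)furan 2 (C14–C15 bond; the furan is bought).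

Assumption: the chain is numbered C1 (lactone carbonyl) to C15 (CH2 on the furan); (2E,6E)-farnesyl chloride and 3-(chloromethyl)furan are taken as commercial.

**Route**

Step 1
Reactants: 1 (2E,6E)-farnesyl chloride; 2 3-(chloromethyl)furan
Product: 4 3-[(3E,7E)-4,8,12-trimethyltrideca-3,7,11-trien-1-yl]furan (ambliofuran), via furan-3-ylmethylmagnesium chloride 3 (not isolated)
Conditions: Mg, THF, 0 °C (2 to 3); then 1, Li2CuCl4 (3 mol%), THF, 0 °C
Reagents that add atoms: none
Why: Copper-catalysed sp3–sp3 Grignard cross-coupling (Kochi–Schlosser type) of the furylmethyl Grignard with the primary allylic chloride goes at the unsubstituted terminus (SN2, not SN2') with both E alkenes kept, and the copper catalyst suppresses attack through the furan ring; no stereocenter is formed.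

Step 2
Reactants: 4 ambliofuran
Product: 5 (2E,6E,10E)-13-(furan-3-yl)-2,6,10-trimethyltrideca-2,6,10-trien-1-ol
Conditions: SeO2 (0.2 equiv), t-BuOOH (3 equiv), salicylic acid (0.1 equiv), CH2Cl2, rt
Reagents that add atoms: selenium dioxide O=[Se]=O (delivers the oxygen, catalytic); tert-butyl hydroperoxide CC(C)(C)OO (restores it)
Why: Allylic C–H oxidation with SeO2 (ene reaction then 2,3-sigmatropic shift, catalytic Sharpless–Umbreit variant) is selective for the E methyl of the terminal isopropylidene group of polyprenyl chains and gives the E allylic alcohol, while the 3-alkylfuran tolerates the neutral conditions.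

Step 3
Reactants: 5 (2E,6E,10E)-13-(furan-3-yl)-2,6,10-trimethyltrideca-2,6,10-trien-1-ol
Product: 6 [(2R,3R)-3-[(3E,7E)-10-(furan-3-yl)-3,7-dimethyldeca-3,7-dien-1-yl]-2-methyloxiran-2-yl]methanol
Conditions: Ti(OiPr)4 (10 mol%), D-(−)-diethyl tartrate (12 mol%), t-BuOOH, 4 Å MS, CH2Cl2, −20 °C
Reagents that add atoms: tert-butyl hydroperoxide CC(C)(C)OO
Why: Sharpless asymmetric epoxidation touches only the alkene of the allylic alcohol (the other two trisubstituted alkenes and the furan carry no directing hydroxyl), and D-(−)-tartrate delivers oxygen to the face that gives the (2R,3R) epoxide, which fixes both future C–O stereocenters C4 and C5.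

Step 4
Reactants: 6 [(2R,3R)-3-[(3E,7E)-10-(furan-3-yl)-3,7-dimethyldeca-3,7-dien-1-yl]-2-methyloxiran-2-yl]methanol
Product: 8 ethyl 3-[(2R,3R)-3-[(3E,7E)-10-(furan-3-yl)-3,7-dimethyldeca-3,7-dien-1-yl]-2-methyloxiran-2-yl]propanoate, via epoxy triflate 7 (not isolated)
Conditions: Tf2O, 2,6-lutidine, CH2Cl2, −78 °C; then LiCH2CO2Et (EtOAc + LiN(SiMe3)2), THF/DMPU, −78 to −40 °C
Reagents that add atoms: ethyl acetate CCOC(C)=O; trifluoromethanesulfonic anhydride O=S(=O)(OS(=O)(=O)C(F)(F)F)C(F)(F)F (in 7 only)
Why: O-triflation followed by SN2 enolate alkylation adds C1 and C2; the primary triflate has no β-hydrogen to eliminate and a lithium ester enolate does not open the hindered trisubstituted epoxide, so both stereocenters stay untouched.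

Step 5
Reactants: 8 ethyl 3-[(2R,3R)-3-[(3E,7E)-10-(furan-3-yl)-3,7-dimethyldeca-3,7-dien-1-yl]-2-methyloxiran-2-yl]propanoate
Product: 10 (5S)-5-[(1R,4E,8E)-11-(furan-3-yl)-1-hydroxy-4,8-dimethylundeca-4,8-dien-1-yl]-5-methyloxolan-2-one, via epoxy acid 9 (not isolated)
Conditions: LiOH, THF/H2O, 0 °C to rt; then aq. citric acid to pH 4, rt
Reagents that add atoms: lithium hydroxide [Li+].[OH-]
Why: Saponification then mild acidification frees the γ,δ-epoxy acid, which closes 5-exo at the tertiary epoxide carbon with inversion (C4 becomes S) while the epoxide oxygen stays on C5 as the (R) alcohol; this epoxide-opening lactonisation needs no strong acid, so cationic cyclisation of the polyene onto the epoxide is avoided.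

Step 6
Reactants: 10 (5S)-5-[(1R,4E,8E)-11-(furan-3-yl)-1-hydroxy-4,8-dimethylundeca-4,8-dien-1-yl]-5-methyloxolan-2-one
Product: 11 (5S)-5-[(2R,5R)-5-[(1E,4E)-7-(furan-3-yl)-4-methylhepta-1,4-dien-1-yl]-5-methyloxolan-2-yl]-5-methyloxolan-2-one
Conditions: Pd(OCOCF3)2 (10 mol%), t-BuPyOx (12 mol%, whichever enantiomer gives the drawn C8 configuration), O2 (1 atm), 3 Å MS, toluene, 50 °C
Reagents that add atoms: none
Why: Proposed new method: a ligand-controlled aerobic Wacker-type cycloetherification of a hindered secondary alcohol onto one trisubstituted alkene of a polyene, in which the divalent palladium alkoxide adds syn across C8=C9 in the 5-exo mode through a chair-like transition state with the lactone group pseudo-equatorial and therefore trans to the palladium-bearing C9 (the 2R,5R ring), the tert-butyl group of the pyridine-oxazoline being intended to block the face that leads to the cis ring; the alkylpalladium has β-hydrogens only on C10 because C8 is fully substituted, so syn β-hydride elimination can only give the E C9=C10 alkene, and O2 then returns zerovalent palladium to the divalent state; the chelating ligand should leave no open site for ketone formation from the alkoxide or for Pd–H re-insertion, and C12=C13 has no tethered nucleophile; the closest known reactions are the racemic aerobic palladium/pyridine cyclisation of primary alkenols onto trisubstituted alkenes and the pyridine-oxazoline–palladium enantioselective aza-Wacker cyclisation of sulfonamides.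

**Compound list**

1 | (2E,6E)-farnesyl chloride | ClC/C=C(C)/CC/C=C(C)/CCC=C(C)C | starting material
2 | 3-(chloromethyl)furan | ClCc1ccoc1 | starting material
3 | (furan-3-ylmethyl)magnesium chloride (not isolated) | Cl[Mg]Cc1ccoc1 | intermediate
4 | 3-[(3E,7E)-4,8,12-trimethyltrideca-3,7,11-trien-1-yl]furan (ambliofuran) | CC(C)=CCC/C(C)=C/CC/C(C)=C/CCc1ccoc1 | intermediate
5 | (2E,6E,10E)-13-(furan-3-yl)-2,6,10-trimethyltrideca-2,6,10-trien-1-ol | OC/C(C)=C/CC/C(C)=C/CC/C(C)=C/CCc1ccoc1 | intermediate
6 | [(2R,3R)-3-[(3E,7E)-10-(furan-3-yl)-3,7-dimethyldeca-3,7-dien-1-yl]-2-methyloxiran-2-yl]methanol | OC[C@@]1(C)O[C@@H]1CC/C(C)=C/CC/C(C)=C/CCc1ccoc1 | intermediate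
7 | [(2R,3R)-3-[(3E,7E)-10-(furan-3-yl)-3,7-dimethyldeca-3,7-dien-1-yl]-2-methyloxiran-2-yl]methyl trifluoromethanesulfonate (not isolated) | FC(F)(F)S(=O)(=O)OC[C@@]1(C)O[C@@H]1CC/C(C)=C/CC/C(C)=C/CCc1ccoc1 | intermediate
8 | ethyl 3-[(2R,3R)-3-[(3E,7E)-10-(furan-3-yl)-3,7-dimethyldeca-3,7-dien-1-yl]-2-methyloxiran-2-yl]propanoate | CCOC(=O)CC[C@@]1(C)O[C@@H]1CC/C(C)=C/CC/C(C)=C/CCc1ccoc1 | intermediate
9 | 3-[(2R,3R)-3-[(3E,7E)-10-(furan-3-yl)-3,7-dimethyldeca-3,7-dien-1-yl]-2-methyloxiran-2-yl]propanoic acid (not isolated) | OC(=O)CC[C@@]1(C)O[C@@H]1CC/C(C)=C/CC/C(C)=C/CCc1ccoc1 | intermediate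
10 | (5S)-5-[(1R,4E,8E)-11-(furan-3-yl)-1-hydroxy-4,8-dimethylundeca-4,8-dien-1-yl]-5-methyloxolan-2-one | O=C1CC[C@](C)(O1)[C@H](O)CC/C(C)=C/CC/C(C)=C/CCc1ccoc1 | intermediate
11 | (5S)-5-[(2R,5R)-5-[(1E,4E)-7-(furan-3-yl)-4-methylhepta-1,4-dien-1-yl]-5-methyloxolan-2-yl]-5-methyloxolan-2-one | C/C(=C\CCc1ccoc1)C/C=C/[C@@]1(C)CC[C@H]([C@]2(C)CCC(=O)O2)O1 | target

**Step count and risks**

Total steps: 6. Longest linear sequence: 6 steps (1 or 2 to 11).

The three steps most likely to fail:

Step 6 (the proposed cyclisation). The hindered secondary alcohol may be oxidised to the ketone instead of adding to the alkene, Pd–H may move the new alkene into conjugation with C12=C13, and the ligand enantiomer matched with the substrate bias has to be chosen by trial. The fallback sets out from 10 and comes back at 11 with known selenium chemistry. N-(Phenylselanyl)phthalimide and catalytic camphorsulfonic acid in CH2Cl2 at −78 °C close the ring by anti selenoetherification to give (5S)-5-[(2R,5R)-5-[(1S,4E)-7-(furan-3-yl)-4-methyl-1-(phenylselanyl)hept-4-en-1-yl]-5-methyloxolan-2-yl]-5-methyloxolan-2-one F1, from which the 2,5-cis ring isomer is removed by chromatography. H2O2/pyridine at 0 °C then forms the selenoxide, whose syn elimination can only go toward C10 and gives the E alkene of 11.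

Step 4 (alkylation of the epoxy triflate). The triflate sits next to a fully substituted carbon and may react slowly or decompose before the enolate attacks. The fallback sets out from 6 and comes back at 8 by olefination instead of substitution. Parikh–Doering oxidation (SO3·pyridine, DMSO, iPr2NEt) gives (2S,3R)-3-[(3E,7E)-10-(furan-3-yl)-3,7-dimethyldeca-3,7-dien-1-yl]-2-methyloxirane-2-carbaldehyde F2. A Wittig reaction with Ph3P=CHCO2Et gives ethyl (2E)-3-[(2R,3R)-3-[(3E,7E)-10-(furan-3-yl)-3,7-dimethyldeca-3,7-dien-1-yl]-2-methyloxiran-2-yl]prop-2-enoate F3. Diimide (2-nitrobenzenesulfonohydrazide, Et3N) then saturates only the conjugated disubstituted alkene and delivers 8.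

Step 2 (SeO2 oxidation in the presence of the furan and three alkenes). Conversion has to be stopped early, yields of such oxidations are modest, and the furan or an internal allylic position may be attacked. The fallback sets out from 1 and comes back at 5 by oxidising before the furan is attached. KOAc in DMF gives (2E,6E)-3,7,11-trimethyldodeca-2,6,10-trien-1-yl acetate F4. SeO2/t-BuOOH gives (2E,6E,10E)-12-hydroxy-3,7,11-trimethyldodeca-2,6,10-trien-1-yl acetate F5. Copper-catalysed substitution of the allylic acetate by Grignard reagent 3 (2.5 equiv, Li2CuCl4, THF, −20 °C) then gives 5.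

**Further compounds**

F1 | step 6 | (5S)-5-[(2R,5R)-5-[(1S,4E)-7-(furan-3-yl)-4-methyl-1-(phenylselanyl)hept-4-en-1-yl]-5-methyloxolan-2-yl]-5-methyloxolan-2-one | C/C(=C\CCc1ccoc1)CC[C@H]([Se]c1ccccc1)[C@@]1(C)CC[C@H]([C@]2(C)CCC(=O)O2)O1
F2 | step 4 | (2S,3R)-3-[(3E,7E)-10-(furan-3-yl)-3,7-dimethyldeca-3,7-dien-1-yl]-2-methyloxirane-2-carbaldehyde | O=C[C@@]1(C)O[C@@H]1CC/C(C)=C/CC/C(C)=C/CCc1ccoc1
F3 | step 4 | ethyl (2E)-3-[(2R,3R)-3-[(3E,7E)-10-(furan-3-yl)-3,7-dimethyldeca-3,7-dien-1-yl]-2-methyloxiran-2-yl]prop-2-enoate | CCOC(=O)/C=C/[C@@]1(C)O[C@@H]1CC/C(C)=C/CC/C(C)=C/CCc1ccoc1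
F4 | step 2 | (2E,6E)-3,7,11-trimethyldodeca-2,6,10-trien-1-yl acetate | CC(=O)OC/C=C(C)/CC/C=C(C)/CCC=C(C)C
F5 | step 2 | (2E,6E,10E)-12-hydroxy-3,7,11-trimethyldodeca-2,6,10-trien-1-yl acetate | CC(=O)OC/C=C(C)/CC/C=C(C)/CC/C=C(C)/CO
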